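**Retrosynthetic overview**
1. 2-Nonadecyl-1,4-benzoquinone ⇒ nonadecylhydroquinone (oxidation comes last) ⇒ its dimethyl ether (O-demethylation).
2. Saturated C19 chain ⇒ aryl ketone ⇒ E-enone ⇒ β-hydroxy ketone ArCO–CH2–CH(OH)–C16H33 (deoxygenation, hydrogenation, dehydration).
3. Key disconnection at C2–C3 of the chain: intermolecular directed aldol addition of the lithium enolate of 2',5'-dimethoxyacetophenone to heptadecanal.
4. Heptadecanal ⇒ 1-octadecene by ozonolysis. The cheap even-numbered olefin gives the odd C17 piece, and 2 + 17 = 19 chain carbons.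
5. Rings: none is formed. The single six-membered carbocycle is bought with the acetophenone and only changes oxidation level at the end.

Assumption: the SMILES holds no stereocentre and no stereogenic acyclic double bond, so the target is achiral and there is no enantiomer to select. The side chain is read as unbranched n-nonadecyl (19 carbons).

**Step 1**
Reactants: 1 1-octadecene
Product: 3 heptadecanal, via secondary ozonide 2 (not isolated)
Conditions: O3/O2, CH2Cl2 (0.05 M), −78 °C, N2 purge; PPh3 (1.2 equiv), −78 °C to rt
Reagents that add atoms: ozone, [O-][O+]=O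
Why: Criegee ozonolysis cleaves the terminal C=C and PPh3 reduces the secondary ozonide to the aldehyde without over-oxidation, so loss of the terminal CH2 turns the C18 olefin into the C17 aldehyde, and no stereocentre survives.

**Step 2**
Reactants: 4 1-(2,5-dimethoxyphenyl)ethanone (2',5'-dimethoxyacetophenone); 3 heptadecanal
Product: 7 rac-3-hydroxy-1-(2,5-dimethoxyphenyl)nonadecan-1-one, via lithium enolate 5 (not isolated), via lithium aldolate 6 (not isolated)
Conditions: 4 (1.1 equiv), LiN(SiMe3)2 (1.05 equiv), THF, −78 °C, 45 min; 3 (1.0 equiv) in THF, −78 °C, 1 h; AcOH (1.2 equiv), −78 °C to rt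
Reagents that add atoms: none
Why: In this directed crossed aldol addition the ketone has one enolisable site and is fully converted to its lithium enolate before the enolisable aldehyde arrives at −78 °C, which suppresses self-condensation, while the cold AcOH quench blocks retro-aldol, and the new C3 carbinol centre forms as a racemate that step 3 erases.

**Step 3**
Reactants: 7 rac-3-hydroxy-1-(2,5-dimethoxyphenyl)nonadecan-1-one
Product: 9 (E)-1-(2,5-dimethoxyphenyl)nonadec-2-en-1-one, via mesylate 8 (not isolated)
Conditions: MsCl (1.5 equiv), Et3N (4 equiv), CH2Cl2, 0 °C to rt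
Reagents that add atoms: none
Why: Mesylation followed by E1cB elimination of the β-mesyloxy ketone gives the conjugated E-enone under mild conditions that do not trigger retro-aldol, which removes the stereocentre, and the alkene geometry does not matter because the alkene is hydrogenated next.

**Step 4**
Reactants: 9 (E)-1-(2,5-dimethoxyphenyl)nonadec-2-en-1-one
Product: 10 saturated ketone 1-(2,5-dimethoxyphenyl)nonadecan-1-one
Conditions: H2 (1 atm), 10% Pd/C, EtOAc, rt
Reagents that add atoms: none
Why: Heterogeneous catalytic hydrogenation saturates the conjugated C=C much faster than it touches the aryl ketone or the arene, and any over-reduced benzylic alcohol converges on the same product in step 5.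

**Step 5**
Reactants: 10 saturated ketone 1-(2,5-dimethoxyphenyl)nonadecan-1-one
Product: 12 2-nonadecyl-1,4-dimethoxybenzene, via benzylic alcohol 11 (not isolated)
Conditions: Et3SiH (3 equiv), CF3CO2H/CH2Cl2 1:1, 0 °C to rt
Reagents that add atoms: none
Why: In this ionic hydrogenation (Kursanov–Parnes reduction) the protonated aryl ketone takes hydride from Et3SiH, the racemic benzylic alcohol ionises to a cation stabilised by the ortho-methoxy group, and a second hydride gives the CH2 with no stereocentre left, while the methyl ethers and the chain are inert.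

**Step 6**
Reactants: 12 2-nonadecyl-1,4-dimethoxybenzene
Product: 14 nonadecylhydroquinone (2-nonadecylbenzene-1,4-diol), via bis(dibromoboryl) ether 13 (not isolated)
Conditions: BBr3 (3 equiv), CH2Cl2, −78 °C to rt, N2; H2O, 0 °C
Reagents that add atoms: none
Why: In this Lewis-acid aryl methyl ether cleavage BBr3 binds each ether oxygen, bromide removes the methyl group by SN2, and hydrolysis of the aryl borates frees the hydroquinone, with no other reactive group in the molecule.

**Step 7**
Reactants: 14 nonadecylhydroquinone (2-nonadecylbenzene-1,4-diol)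
Product: 15 target 2-nonadecylcyclohexa-2,5-diene-1,4-dione (2-nonadecyl-1,4-benzoquinone)
Conditions: Ag2O (2 equiv), Na2SO4, Et2O, rt, dark; filter, concentrate
Reagents that add atoms: none
Why: Ag2O dehydrogenates the hydroquinone to the p-benzoquinone by a two-electron oxidation under neutral anhydrous conditions, so the base- and light-sensitive monoalkylquinone is obtained by filtration alone and no stereocentre is involved.

**Compound list**
1 | 1-octadecene | CCCCCCCCCCCCCCCCC=C | starting material
2 | 3-hexadecyl-1,2,4-trioxolane (secondary ozonide, racemic, not isolated) | CCCCCCCCCCCCCCCCC1OCOO1 | intermediate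
3 | heptadecanal | CCCCCCCCCCCCCCCCC=O | intermediate
4 | 1-(2,5-dimethoxyphenyl)ethanone (2',5'-dimethoxyacetophenone) | CC(=O)c1cc(OC)ccc1OC | starting material
5 | lithium 1-(2,5-dimethoxyphenyl)ethenolate (lithium enolate, not isolated) | [Li]OC(=C)c1cc(OC)ccc1OC | intermediate
6 | lithium alkoxide of 7 (lithium aldolate, racemic, not isolated) | CCCCCCCCCCCCCCCCC(O[Li])CC(=O)c1cc(OC)ccc1OC | intermediate
7 | rac-3-hydroxy-1-(2,5-dimethoxyphenyl)nonadecan-1-one | CCCCCCCCCCCCCCCCC(O)CC(=O)c1cc(OC)ccc1OC | intermediate
8 | rac-1-(2,5-dimethoxyphenyl)-1-oxononadecan-3-yl methanesulfonate (not isolated) | CCCCCCCCCCCCCCCCC(OS(C)(=O)=O)CC(=O)c1cc(OC)ccc1OC | intermediate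
9 | (E)-1-(2,5-dimethoxyphenyl)nonadec-2-en-1-one | CCCCCCCCCCCCCCCC/C=C/C(=O)c1cc(OC)ccc1OC | intermediate
10 | 1-(2,5-dimethoxyphenyl)nonadecan-1-one | CCCCCCCCCCCCCCCCCCC(=O)c1cc(OC)ccc1OC | intermediate
11 | rac-1-(2,5-dimethoxyphenyl)nonadecan-1-ol (not isolated) | CCCCCCCCCCCCCCCCCCC(O)c1cc(OC)ccc1OC | intermediate
12 | 2-nonadecyl-1,4-dimethoxybenzene | CCCCCCCCCCCCCCCCCCCc1cc(OC)ccc1OC | intermediate
13 | 2-nonadecyl-1,4-phenylene bis(dibromoborinate) (not isolated) | CCCCCCCCCCCCCCCCCCCc1cc(OB(Br)Br)ccc1OB(Br)Br | intermediate
14 | 2-nonadecylbenzene-1,4-diol | CCCCCCCCCCCCCCCCCCCc1cc(O)ccc1O | intermediate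
15 | 2-nonadecylcyclohexa-2,5-diene-1,4-dione (achiral) | CCCCCCCCCCCCCCCCCCCC1=CC(=O)C=CC1=O | target

Total step count: 7. Longest linear sequence: 7 steps (1 → 3 → 7 → 9 → 10 → 12 → 14 → 15). Fragment 4 is used as bought.

**Three steps most likely to fail**

(a) The aldol addition (step 2). Heptadecanal is enolisable, waxy and poorly soluble at −78 °C. Proton transfer to the basic enolate, slow addition or retro-aldol can therefore cut the yield. The fallback is a Mukaiyama aldol addition that sets out from 4 and comes back at 7.
- 4 is silylated with Me3SiOSO2CF3/Et3N in CH2Cl2 at 0 °C to the isolable silyl enol ether {[1-(2,5-dimethoxyphenyl)ethenyl]oxy}trimethylsilane F1.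
- F1 is added to 3 pre-complexed with TiCl4 in CH2Cl2 at −78 °C, and aqueous work-up gives 7.
- The aldehyde is activated by a Lewis acid and never meets a strong base. The silyl group leaves as Me3SiCl.

(b) The ketone deoxygenation (step 5). The benzylic cation may alkylate a second electron-rich arene (Friedel–Crafts dimer), or the waxy ketone may react sluggishly in the acidic medium. The fallback replaces the cationic reduction by a stepwise sequence that sets out from 10 and comes back at 12.
- NaBH4 in THF/MeOH reduces 10 to the benzylic alcohol 11, which is isolated this time.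
- Catalytic p-TsOH in refluxing toluene (Dean–Stark) dehydrates 11 to the styrene (E)-2-(nonadec-1-en-1-yl)-1,4-dimethoxybenzene F2.
- H2 over 10% Pd/C in EtOAc saturates F2 to give 12.

(c) The ozonolysis (step 1).
- 1-Octadecene can crystallise from CH2Cl2 at −78 °C.
- Technical olefin carries internal and vinylidene isomers whose cleavage products are hard to remove from the air-sensitive aldehyde 3.
- For the same reason, 3 should be used at once.

The fallback sets out from 1 and comes back at 3.
- Upjohn dihydroxylation (catalytic OsO4, N-methylmorpholine N-oxide, acetone/t-BuOH/H2O, rt) gives crystalline rac-octadecane-1,2-diol F3.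
- F3 is recrystallised free of isomer-derived material.
- Malaprade glycol cleavage with NaIO4 in THF/H2O at rt then delivers 3.

**Further compounds**
F1 | step 2 | {[1-(2,5-dimethoxyphenyl)ethenyl]oxy}trimethylsilane | C=C(O[Si](C)(C)C)c1cc(OC)ccc1OC
F2 | step 5 | (E)-2-(nonadec-1-en-1-yl)-1,4-dimethoxybenzene | CCCCCCCCCCCCCCCCC/C=C/c1cc(OC)ccc1OC
F3 | step 1 | rac-octadecane-1,2-diol | CCCCCCCCCCCCCCCCC(O)CO
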